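Two questions stand on this flask:

* product at 6.0 min, in percent of the substrate charged
* part of the substrate charged that has reacted at 6.0 min

| setting | gamma | delta | flask |
|---|---|---|---|
| substrate | 0.10 M | 0.10 M | 0.10 M |
| reagent in the second phase | 0.10 M | 0.40 M | 0.200 M |
| remark | run made earlier | run made earlier |  |
| time |  |  | 6.0 min |
| volume of the second phase over the first |  |  | 0.50 |

| run | time / min | product / % | substrate / % |
|---|---|---|---|
| gamma | 0.333 | 18.1 | 82.4 |
| gamma | 1.00 | 39.6 | 59.7 |
| gamma | 1.50 | 50.9 | 49.4 |
| gamma | 2.50 | 61.1 | 38.6 |
| gamma | 4.00 | 69.5 | 30.7 |
| gamma | 5.00 | 73.4 | 26.1 |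
| delta | 0.333 | 53.2 | 47.2 |
| delta | 1.00 | 85.5 | 13.8 |
| delta | 1.50 | 92.8 | 5.4 |
| delta | 2.50 | 99.9 | 2.9 |
| delta | 4.00 | 100.5 | 0.7 |
| delta | 5.00 | 99.7 | 0.8 |

(each reading ± 1 percentage point)

- in the second phase: reagent in the second phase; everything else is in the first
- charges count per volume of the first phase; a concentration in a rate is the amount of a species over the volume of its own phase; every rate counts per litre of the first phase
- the numbers in the tables scatter by 1 percentage point (one standard deviation)
- what may be going on: reagent in the reaction phase <-> reagent in the second phase; 2 reagent in the reaction phase -> homo dimer; substrate + reagent in the reaction phase -> product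
- the earlier runs hold the two phases in the same ratio of volumes as the flask asked about

Gamma looks contradictory. Its substrate reads 49.4% at 1.50 min, yet still 26.1% at 5.00 min, where a steady half-life would leave 9.92%. The charges clear this up: gamma's are equal and each substrate takes one reagent, so the reagent shrinks with the substrate. If nothing else took reagent, the reciprocal of the substrate would grow in a straight line. Gamma's last reading gives a constant of 5.66 M⁻¹ min⁻¹ on the charges and its reading at 1.50 min gives 6.83 M⁻¹ min⁻¹, so the line read from gamma bends a little.

What can be frozen is the surplus, reagent charged minus substrate charged, which is 0.100 M in this flask. Late in a run with a surplus, at this ratio of volumes and with no reagent going elsewhere, the substrate decays pseudo-first-order at the constant times the surplus. For delta this gives 1.70 min⁻¹, and its readings at 1.00 min and 1.50 min, with their scatter, give 1.88 min⁻¹. For this flask the same reckoning, counting the reagent's fall from charge to surplus, estimates 1.67% of the substrate left, so 98.3% reacted.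

The forecast, holding that “transfer looks fast and partition simply folds into k”, gave 97.7% of product and 97.8% reacted, a little below this reckoning.

The flask gives 96.4% of product and 96.4% reacted.

    reagent in the reaction phase ⇌ reagent in the second phase, rate k1*([reagent in the reaction phase] - [reagent in the second phase]/K1) per volume of the first phase (partition coefficient = 0.530, kL = 0.0795 s⁻¹)
    2 reagent in the reaction phase → homo dimer (k = 0.0217 M⁻¹ s⁻¹)
    substrate + reagent in the reaction phase → product (k = 0.160 M⁻¹ s⁻¹)

Substrate left in the flask is 3.6%, about twice the estimate. Early in the flask, at 0.0407 min, the product step uses reagent in the reaction phase 3.9 times as fast as the homo dimer step; at 6.00 min the figure is 0.41, and the homo dimer holds 0.0624 M of the reagent charged against a surplus of 0.100 M.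

In a neighbouring flask with 0.40 M of substrate, all else as here, the surplus is −0.200 M, so reagent becomes the limiting reagent and caps product at 50.0%. That flask gives 47.4%, with 52.6% of its substrate left.

The numbers in the tables are simulated for substances that don't exist; the scatter is artificial.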